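(The earlier runs and the new flask were computed for an exercise, noise included.)

**Time of reading.** At 50 min we read a running total, the share of target in what became target or side product, and such a total follows its input as a running mean does. Substrate opens to the open intermediate, partner gives the second intermediate, these two make target, and substrate with target makes side product, so the side step needs c_substrate and c_target together.

| setting | spring | autumn | beta | alpha |
|---|---|---|---|---|
| substrate | 13 mM | 13 mM | 13 mM | 13 mM |
| partner | 1.4 equiv | 2.3 equiv | 1.00 equiv | 2.00 equiv |
| temperature | 75 °C | 86 °C | 70 °C | 90 °C |
| remark | run made earlier | run made earlier |  |  |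
| time |  |  | 50 min | 50 min |

| run | time / min | target / % | side product / % |
|---|---|---|---|
| spring | 6.00 | 1.6 | 0.3 |
| spring | 15.0 | 0 | 0 |
| spring | 30.0 | 5.4 | 1.9 |
| spring | 50.0 | 10.6 | 7.5 |
| autumn | 3.00 | 0 | 0 |
| autumn | 8.00 | 5.6 | 1.1 |
| autumn | 15.0 | 13.9 | 2.1 |
| autumn | 25.0 | 28.4 | 10.4 |

(each reading ± 1 percentage point)

1. which one finishes higher in share of target in all that became target or side product ("neither" within 2 percentage points) (beta / alpha / neither)
2. share of target in all that became target or side product, beta
3. share of target in all that became target or side product, alpha

- a species is counted by the substrate in it: one side product counts as two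
- steps under discussion: open intermediate + second intermediate -> target; partner -> second intermediate; substrate + target -> side product; substrate -> open intermediate

**Which numbers count.** The input is target's part of what is newly made over one interval, and it rests on the last two readings of a run. In spring a scatter of 1 percentage point on the last side product moves it by 4.1 points, on the last target by 4.4 points, and the readings at 6.00 min and 15.0 min do not enter.

**The number.** In spring, between 30.0 min and 50.0 min, it is 48.1%, the marginal share (instantaneous selectivity), against a total of 58.6%. In autumn it is 63.6% against 73.2%, so, as these scattered readings stand, both totals were still falling at their last reading. We put beta near spring's total and alpha above autumn's.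

**The forecast.** It says alpha, with beta at 60% (48% to 72%) and alpha at 75% (64% to 84%); of alpha's falling substrate it says “starves the side reaction, which needs substrate”.

**The flask.** Alpha finishes higher, at 81.6% against 68.2% for beta.

    open intermediate + second intermediate → target (k = 0.760 M⁻¹ s⁻¹, Ea = 39.0 kJ mol⁻¹)
    partner → second intermediate (k = 1.90 × 10⁻⁴ s⁻¹, Ea = 111 kJ mol⁻¹)
    substrate + target → side product (k = 0.0850 M⁻¹ s⁻¹, Ea = 63.0 kJ mol⁻¹)
    substrate → open intermediate (k = 0.00150 s⁻¹, Ea = 103 kJ mol⁻¹)
    (constants at 90 °C)

In alpha, substrate was down to 7.99% at 25.0 min with side product at 11.5%; by 50.0 min, with substrate at 0.344%, open intermediate and second intermediate had taken target from 37.2% to 68.6%, while side product reached 15.4%. That interval's marginal share in alpha, the quantity we read as 48.1% from the spring readings, is 88.9%, more than alpha's total of 81.6%. In beta left until 180 min, the marginal share after 50.0 min is 50.7%, less than 68.2%, and that flask's total reads 54.7%.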